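Each complex with one exchanged cost one incoming ligand, so I counted turnovers. I defined n as incoming ligand charged over starting complex charged, the exchanges available per complex: 1.20 for Monday's and 1.80 for Sunday's.

| flask | starting complex | incoming ligand | remark | time |
|---|---|---|---|---|
| east | 0.075 M | 0.060 M | run made earlier |  |
| north | 0.025 M | 0.060 M | run made earlier |  |
| Monday's | 0.050 M | 0.0600 M |  | 10 h |
| Sunday's | 0.050 M | 0.0900 M |  | 10 h |

| run | time / h | starting complex / % | complex with one exchanged / % |
|---|---|---|---|
| east | 0.250 | 41.4 | 46.9 |
| east | 0.500 | 40.5 | 48.0 |
| east | 0.833 | 41.3 | 48.6 |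
| east | 1.33 | 40.4 | 48.8 |
| east | 2.00 | 40.1 | 48.0 |
| east | 4.00 | 40.5 | 48.0 |
| north | 0.250 | 11.6 | 35.3 |
| north | 0.667 | 5.4 | 25.8 |
| north | 1.33 | 4.2 | 21.9 |
| north | 2.00 | 4.0 | 21.2 |
| north | 2.50 | 4.6 | 21.6 |
| north | 4.00 | 4.1 | 20.5 |

(each reading ± 0.5 percentage points)

- part of the starting complex that has reacted at the end, Monday's
- part of the starting complex that has reacted at the end, Sunday's
- what raising the concentration of incoming ligand from its lowest to its highest value here does to the part of the starting complex that has reacted (changes below 5 percentage points count as none) (no change / it rises / it falls)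

East had n = 0.800 and north 2.40. By 2.00 h both had stopped moving, with 59.5% of the starting complex reacted in east and 95.9% in north. If the unseen remainder carried 3 exchanges, the last readings counted 0.825 exchanges per complex in east and 2.47 in north, close to n, so I took n as the exchanges made. My own reckoning went no further: both new values of n, 1.20 and 1.80, lay between east's and north's, so I put both answers between those plateaus, rising with n.

The forecast gave 74% for Monday's and 87% for Sunday's, with the trend: it rises. It held that “nearly all incoming ligand is consumed”.

The flasks gave 74.0% and 87.4%, and the trend: it rises, by 13 percentage points.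

    crystals ⇌ leaving ligand, rate k1*(cs1 - [leaving ligand]) while solid is left; crystals form when [leaving ligand] > cs1 (solubility = 39.0 mM, k = 0.0898 s⁻¹)
    starting complex + incoming ligand ⇌ leaving ligand + complex with one exchanged (K = 2.00, k = 0.471 L mol⁻¹ s⁻¹)
    leaving ligand → by-product carried off (k = 0.00300 s⁻¹)
    leaving ligand + starting complex ⇌ idle adduct, settled at all times (K = 6.40 L mol⁻¹)
    complex with two exchanged + incoming ligand ⇌ leaving ligand + complex with three exchanged (K = 4.94, k = 1.03 L mol⁻¹ s⁻¹)
    complex with one exchanged + incoming ligand ⇌ leaving ligand + complex with two exchanged (K = 0.104, k = 1.38 L mol⁻¹ s⁻¹)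

Incoming ligand, the limiting reagent, stood at 0% of its charge in Sunday's, and the exchanges there counted 1.80 per complex, as n said. Removal of leaving ligand in Sunday's had half its turnover behind it by 0.142 h, far sooner than 10 h. In Monday's the exchanges counted 1.20 per complex, against n = 1.20. The neighbour of Sunday's with 0.20 M of starting complex had n = 0.450, counted 0.450 exchanges per complex, and reached 40.1% reacted.

The earlier runs and the new flask were generated by integration from invented constants, and the scatter is random.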